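**Plan**

1. Locants (fluorene type): dione ring C1(=O)–C2=C3–C4(=O); ring-fusion carbons C4a (benzylic, quaternary) and C9a (prenyl-bearing); benzylic C9; arene oxygens on C5 and C8; bridge C9–C10H=C11(CH3)–C12H2–C4a.
2. Retrosynthesis: the aryl methyl ethers and the C2=C3 double bond are adjusted last; the bridge bond C4a–C12 is cut (enolate alkylation); C4–C4a is cut as the C(=O)–C(OH) bond of an acyloin (key ring closure); C9a–C1 and C9a–prenyl are cut to a 1-indanone enolate; C9–C10 is cut to 4,7-dimethoxyinden-1-one and a (Z)-alkenylboronate.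
3. Forward: the arene and the five-membered ring are bought as 4,7-dimethoxyindan-1-one; C9 and then C9a are substituted; the six-membered dione ring is closed onto the indanone carbonyl; the bridging cyclohexene is closed next; desaturation and demethylation finish.
4. Enabling feature: C4a is a member of the five-membered ring bound directly to the arene (next to the oxygenated C5) and is alpha to the C4 carbonyl, while C1 and C4 stand 1,4 across the six-membered ring. At ketone oxidation level C4a is therefore the carbonyl of a 1-indanone and C4 an aldehyde four atoms away on the C1 acyl chain, which is the pairing for a crossed benzoin.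
5. Stereochemistry: C9 from the (R)-BINAP/rhodium conjugate addition; C9a from two enolate reactions anti to the C9 group (prenyl first, acyl second, so prenyl ends cis to the C9 chain); C4a from the tethers (cis 6/5 fusion in the benzoin, then alkylation from the face of the C9 chain).

Key step: step 10

Remark: 4,7-dimethoxyindan-1-one, prop-2-yn-1-ol and 4,4-dimethoxybutanal are taken as purchasable. The sense of induction in step 5 is assigned by analogy with 2-cyclopentenone; the other BINAP antipode would be used if it proved opposite.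

**Route**

Step 1
Reactants: 1 prop-2-yn-1-ol
Product: 3 (Z)-3-iodo-2-methylprop-2-en-1-ol, via alkenylmagnesium alkoxide 2 (not isolated)
Conditions: MeMgBr (2.5 equiv), CuI (10 mol %), THF, −10 °C → rt; then I2, −30 → 0 °C
Reagents that add atoms: methylmagnesium bromide, C[Mg]Br; iodine, II
Why: Copper-catalysed anti-carbomagnesiation of the propargylic alkoxide should deliver methyl to the internal carbon and leave magnesium cis to the CH2O group in a five-membered chelate, and iodinolysis with retention should give the (Z)-alkenyl iodide.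

Step 2
Reactants: 3 (Z)-3-iodo-2-methylprop-2-en-1-ol
Product: 4 tert-butyl{[(Z)-3-iodo-2-methylprop-2-en-1-yl]oxy}dimethylsilane
Conditions: TBSCl, imidazole, CH2Cl2, rt
Reagents that add atoms: tert-butyldimethylsilyl chloride, CC(C)(C)[Si](C)(C)Cl
Why: Routine silylation of a primary alcohol masks the hydroxyl through the later enolate steps.

Step 3
Reactants: 4 tert-butyl{[(Z)-3-iodo-2-methylprop-2-en-1-yl]oxy}dimethylsilane
Product: 5 tert-butyldimethyl{[(Z)-2-methyl-3-(4,4,5,5-tetramethyl-1,3,2-dioxaborolan-2-yl)prop-2-en-1-yl]oxy}silane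
Conditions: B2pin2, PdCl2(PPh3)2 (3 mol %), PPh3 (6 mol %), KOPh, toluene, 50 °C
Reagents that add atoms: bis(pinacolato)diboron, CC1(C)OB(OC1(C)C)B1OC(C)(C)C(C)(C)O1
Why: Miyaura borylation of an alkenyl iodide should proceed with retention of the (Z) geometry and avoids an alkenyllithium, which could suffer silyl migration from oxygen to carbon.

Step 4
Reactants: 6 4,7-dimethoxy-2,3-dihydro-1H-inden-1-one
Product: 8 4,7-dimethoxy-1H-inden-1-one, via silyl enol ether 7 (not isolated)
Conditions: TMSOTf, Et3N, CH2Cl2, 0 °C; then Pd(OAc)2 (1.05 equiv), MeCN, rt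
Reagents that add atoms: none
Why: Saegusa–Ito oxidation of the trimethylsilyl enol ether should give the indenone, which is prone to dimerisation and is carried directly into step 5.

Step 5
Reactants: 8 4,7-dimethoxy-1H-inden-1-one; 5 tert-butyldimethyl{[(Z)-2-methyl-3-(4,4,5,5-tetramethyl-1,3,2-dioxaborolan-2-yl)prop-2-en-1-yl]oxy}silane
Product: 9 (3R)-3-[(Z)-3-(tert-butyldimethylsilyloxy)-2-methylprop-1-en-1-yl]-4,7-dimethoxy-2,3-dihydro-1H-inden-1-one
Conditions: [RhCl(C2H4)2]2 (2.5 mol %), (R)-BINAP (5.5 mol %), KOH (aq., 0.5 equiv), 1,4-dioxane, 40 °C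
Reagents that add atoms: none
Why: Hayashi–Miyaura rhodium-catalysed asymmetric 1,4-addition of the alkenylboron reagent to the cyclic enone should set C3 (the future C9) as R through enone-face selection by the (R)-BINAP–rhodium alkenyl species, with retention of the (Z) geometry.

Step 6
Reactants: 9 (3R)-3-[(Z)-3-(tert-butyldimethylsilyloxy)-2-methylprop-1-en-1-yl]-4,7-dimethoxy-2,3-dihydro-1H-inden-1-one
Product: 11 (2S,3S)-3-[(Z)-3-(tert-butyldimethylsilyloxy)-2-methylprop-1-en-1-yl]-4,7-dimethoxy-2-(3-methylbut-2-en-1-yl)-2,3-dihydro-1H-inden-1-one (2,3-trans), via lithium enolate 10 (not isolated)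
Conditions: LiN(i-Pr)2 (LDA, 1.05 equiv), THF, −78 °C; then prenyl bromide, −78 → −30 °C
Reagents that add atoms: prenyl bromide (1-bromo-3-methylbut-2-ene), CC(C)=CCBr
Why: Alkylation of the kinetic lithium enolate should place prenyl anti to the C3 alkenyl group (2,3-trans), a centre that is made planar again in step 7.

Step 7
Reactants: 11 (2S,3S)-2-prenyl-3-alkenyl indanone; 12 4,4-dimethoxybutanal
Product: 14 (2R,3R)-3-[(Z)-3-(tert-butyldimethylsilyloxy)-2-methylprop-1-en-1-yl]-2-(1-hydroxy-4,4-dimethoxybutyl)-4,7-dimethoxy-2-(3-methylbut-2-en-1-yl)-2,3-dihydro-1H-inden-1-one (carbinol epimers; prenyl cis to the C3 alkenyl group), via lithium enolate 13 (not isolated)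
Conditions: LiN(i-Pr)2 (LDA, 1.1 equiv), THF, −78 °C; then 12, −78 °C; AcOH quench at −78 °C
Reagents that add atoms: none
Why: Aldol addition of the tetrasubstituted lithium enolate should occur on the face anti to the C3 alkenyl group, so the new carbon–carbon bond ends trans to it and prenyl cis, which fixes the quaternary centre (future C9a); the carbinol centre is removed in step 8.

Step 8
Reactants: 14 aldol adduct
Product: 15 (2R,3R)-3-[(Z)-3-(tert-butyldimethylsilyloxy)-2-methylprop-1-en-1-yl]-2-(4,4-dimethoxybutanoyl)-4,7-dimethoxy-2-(3-methylbut-2-en-1-yl)-2,3-dihydro-1H-inden-1-one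
Conditions: Dess–Martin periodinane, CH2Cl2, 0 °C → rt
Reagents that add atoms: none
Why: Dess–Martin oxidation of the secondary carbinol should give the non-enolisable 1,3-diketone without touching the acetal, the silyl ether or the alkenes.

Step 9
Reactants: 15 diketone acetal
Product: 16 4-{(2R,3R)-3-[(Z)-3-hydroxy-2-methylprop-1-en-1-yl]-4,7-dimethoxy-2-(3-methylbut-2-en-1-yl)-1-oxo-2,3-dihydro-1H-inden-2-yl}-4-oxobutanal
Conditions: 1 M HCl (aq.), THF, rt
Reagents that add atoms: water, O
Why: Acid hydrolysis should remove the dimethyl acetal and the primary silyl ether in one operation, and the 2,2-disubstituted 1,3-diketone can neither enolise nor eliminate.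

Step 10
Reactants: 16 keto-aldehyde
Product: 17 (4aS,9R,9aS)-4a-hydroxy-9-[(Z)-3-hydroxy-2-methylprop-1-en-1-yl]-5,8-dimethoxy-9a-(3-methylbut-2-en-1-yl)-2,3,9,9a-tetrahydro-1H-fluorene-1,4(4aH)-dione (cis 4a/9a fusion; 4a-OH, prenyl and C9 chain on one face)
Conditions: 2-(pentafluorophenyl)-6,7-dihydro-5H-pyrrolo[2,1-c][1,2,4]triazol-2-ium tetrafluoroborate (10 mol %), Et3N (20 mol %), toluene, 40 °C
Reagents that add atoms: none
Why: The triazolylidene adds to the aldehyde carbon (C4) to give the Breslow intermediate, an acyl-anion equivalent, which adds to the indanone carbonyl (C4a); proton transfer and loss of the carbene should give the tertiary α-ketol. The closest known reaction type is the carbene-catalysed intramolecular crossed aldehyde–ketone benzoin, which is established for six-membered acyloins and for ketones flanked by a quaternary carbon. The dione ring closes in the 6-exo-trig mode onto the C=O of the indanone. The new stereocentre C4a is controlled by the tether: C1 sits on C9a, so C4 can reach only the face of the C4a carbonyl syn to C1, which gives the cis 6/5 fusion and leaves the hydroxyl on the face of the prenyl group and the C9 chain. The step needs chemoselectivity for benzoin addition at C4a over aldol pathways and over the C1 ketone; the 1,3-diketone cannot enolise because C9a is quaternary, attack at C1 would need a four-membered ring, and the only enolisable site, the aldehyde α-CH2, is addressed only by a weak amine base.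

Step 11
Reactants: 17 α-ketol
Product: 18 (4aR,9R,9aS)-9-[(Z)-3-hydroxy-2-methylprop-1-en-1-yl]-5,8-dimethoxy-9a-(3-methylbut-2-en-1-yl)-2,3,9,9a-tetrahydro-1H-fluorene-1,4(4aH)-dione
Conditions: SmI2 (2.5 equiv), THF/MeOH, −78 °C
Reagents that add atoms: none
Why: Samarium diiodide reduction of an α-hydroxy ketone should cleave the benzylic C–O bond next to the carbonyl and give the α-aryl ketone after protonation of the samarium enolate; the configuration at C4a is immaterial because this carbon is enolised in step 13.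

Step 12
Reactants: 18 α-aryl ketone with free allylic alcohol
Product: 19 (4aR,9R,9aS)-9-[(Z)-3-bromo-2-methylprop-1-en-1-yl]-5,8-dimethoxy-9a-(3-methylbut-2-en-1-yl)-2,3,9,9a-tetrahydro-1H-fluorene-1,4(4aH)-dione
Conditions: CBr4, PPh3, 2,6-lutidine, CH2Cl2, −20 °C
Reagents that add atoms: carbon tetrabromide, BrC(Br)(Br)Br
Why: Appel bromination should convert the primary allylic alcohol into the bromide under neutral conditions at low temperature, which keeps the (Z) geometry needed for ring closure and leaves the ketones untouched.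

Step 13
Reactants: 19 allylic bromide
Product: 20 (4aR,9R,9aS)-5,8-dimethoxy-9a-(3-methylbut-2-en-1-yl)-4a,9-(2-methylprop-1-ene-1,3-diyl)-2,3,9,9a-tetrahydro-1H-fluorene-1,4(4aH)-dione (C12 on C4a, C10 on C9)
Conditions: KOt-Bu (1.05 equiv), t-BuOH/THF, 0 °C → rt
Reagents that add atoms: none
Why: Intramolecular SN2 C-alkylation (6-exo-tet) of the thermodynamic benzylic potassium enolate of the C4 ketone by the (Z)-allylic bromide should form C4a–C12 on the only face the tether from C9 can reach, which sets the quaternary stereocentre C4a with the bridge cis to prenyl, whereas attack through oxygen or at C10 would need an eight- or a four-membered ring.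

Step 14
Reactants: 20 bridged diketone
Product: 22 (4aR,9R,9aS)-5,8-dimethoxy-9a-(3-methylbut-2-en-1-yl)-4a,9-(2-methylprop-1-ene-1,3-diyl)-9,9a-dihydro-1H-fluorene-1,4(4aH)-dione (bis(methyl ether) of the target), via lithium enolate 21 (not isolated)
Conditions: LiN(SiMe3)2 (1.1 equiv), THF, −78 °C; then N-tert-butylbenzenesulfinimidoyl chloride, −78 °C
Reagents that add atoms: none
Why: One-pot enolate dehydrogenation with the sulfinimidoyl chloride (sulfur–carbon bond formation, then syn-elimination) should introduce the C2=C3 double bond, since the two methylenes are the only enolisable positions and either enolate leads to the same ene-dione.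

Step 15
Reactants: 22 ene-dione bis(methyl ether)
Product: 24 CNP0166383.1, (4aR,9R,9aS)-5,8-dihydroxy ene-dione (target), via quinone 23 (not isolated)
Conditions: (NH4)2Ce(NO3)6 (2.5 equiv), MeCN/H2O, 0 °C; then Na2S2O4 (aq.), EtOAc, rt, under argon
Reagents that add atoms: water, O
Why: Oxidative demethylation of the 1,4-dimethoxyarene to the p-quinone with ceric ammonium nitrate, followed by dithionite reduction, should free the hydroquinone without acids or nucleophiles that would attack the prenyl group or the ene-dione.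

**Compound list**

1 | prop-2-yn-1-ol | C#CCO | starting material
2 | bromomagnesium (Z)-3-(bromomagnesio)-2-methylprop-2-en-1-olate | Br[Mg]OC/C(C)=C\[Mg]Br | intermediate
3 | (Z)-3-iodo-2-methylprop-2-en-1-ol | OC/C(C)=C\I | intermediate
4 | tert-butyl{[(Z)-3-iodo-2-methylprop-2-en-1-yl]oxy}dimethylsilane | CC(C)(C)[Si](C)(C)OC/C(C)=C\I | intermediate
5 | tert-butyldimethyl{[(Z)-2-methyl-3-(4,4,5,5-tetramethyl-1,3,2-dioxaborolan-2-yl)prop-2-en-1-yl]oxy}silane | CC(C)(C)[Si](C)(C)OC/C(C)=C\B1OC(C)(C)C(C)(C)O1 | intermediate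
6 | 4,7-dimethoxy-2,3-dihydro-1H-inden-1-one | COc1ccc(OC)c2C(=O)CCc12 | starting material
7 | [(4,7-dimethoxy-1H-inden-3-yl)oxy]trimethylsilane | COc1ccc(OC)c2C(O[Si](C)(C)C)=CCc12 | intermediate
8 | 4,7-dimethoxy-1H-inden-1-one | COc1ccc(OC)c2C(=O)C=Cc12 | intermediate
9 | (3R)-3-[(Z)-3-(tert-butyldimethylsilyloxy)-2-methylprop-1-en-1-yl]-4,7-dimethoxy-2,3-dihydro-1H-inden-1-one | COc1ccc(OC)c2C(=O)C[C@H](/C=C(C)\CO[Si](C)(C)C(C)(C)C)c12 | intermediate
10 | lithium enolate of 9 (C1–O–Li, C1=C2) | COc1ccc(OC)c2C(O[Li])=C[C@H](/C=C(C)\CO[Si](C)(C)C(C)(C)C)c12 | intermediate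
11 | (2S,3S)-3-[(Z)-3-(tert-butyldimethylsilyloxy)-2-methylprop-1-en-1-yl]-4,7-dimethoxy-2-(3-methylbut-2-en-1-yl)-2,3-dihydro-1H-inden-1-one | COc1ccc(OC)c2C(=O)[C@@H](CC=C(C)C)[C@H](/C=C(C)\CO[Si](C)(C)C(C)(C)C)c12 | intermediate
12 | 4,4-dimethoxybutanal | COC(OC)CCC=O | starting material
13 | lithium enolate of 11 (C1–O–Li, C1=C2) | COc1ccc(OC)c2C(O[Li])=C(CC=C(C)C)[C@H](/C=C(C)\CO[Si](C)(C)C(C)(C)C)c12 | intermediate
14 | (2R,3R)-3-[(Z)-3-(tert-butyldimethylsilyloxy)-2-methylprop-1-en-1-yl]-2-(1-hydroxy-4,4-dimethoxybutyl)-4,7-dimethoxy-2-(3-methylbut-2-en-1-yl)-2,3-dihydro-1H-inden-1-one (carbinol epimers) | COc1ccc(OC)c2C(=O)[C@@](CC=C(C)C)(C(O)CCC(OC)OC)[C@H](/C=C(C)\CO[Si](C)(C)C(C)(C)C)c12 | intermediate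
15 | (2R,3R)-3-[(Z)-3-(tert-butyldimethylsilyloxy)-2-methylprop-1-en-1-yl]-2-(4,4-dimethoxybutanoyl)-4,7-dimethoxy-2-(3-methylbut-2-en-1-yl)-2,3-dihydro-1H-inden-1-one | COc1ccc(OC)c2C(=O)[C@@](CC=C(C)C)(C(=O)CCC(OC)OC)[C@H](/C=C(C)\CO[Si](C)(C)C(C)(C)C)c12 | intermediate
16 | 4-{(2R,3R)-3-[(Z)-3-hydroxy-2-methylprop-1-en-1-yl]-4,7-dimethoxy-2-(3-methylbut-2-en-1-yl)-1-oxo-2,3-dihydro-1H-inden-2-yl}-4-oxobutanal | COc1ccc(OC)c2C(=O)[C@@](CC=C(C)C)(C(=O)CCC=O)[C@H](/C=C(C)\CO)c12 | intermediate
17 | (4aS,9R,9aS)-4a-hydroxy-9-[(Z)-3-hydroxy-2-methylprop-1-en-1-yl]-5,8-dimethoxy-9a-(3-methylbut-2-en-1-yl)-2,3,9,9a-tetrahydro-1H-fluorene-1,4(4aH)-dione | CC(C)=CC[C@@]12C(=O)CCC(=O)[C@]1(O)c1c(OC)ccc(OC)c1[C@H]2/C=C(C)\CO | intermediate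
18 | (4aR,9R,9aS)-9-[(Z)-3-hydroxy-2-methylprop-1-en-1-yl]-5,8-dimethoxy-9a-(3-methylbut-2-en-1-yl)-2,3,9,9a-tetrahydro-1H-fluorene-1,4(4aH)-dione | CC(C)=CC[C@@]12C(=O)CCC(=O)[C@@H]1c1c(OC)ccc(OC)c1[C@H]2/C=C(C)\CO | intermediate
19 | (4aR,9R,9aS)-9-[(Z)-3-bromo-2-methylprop-1-en-1-yl]-5,8-dimethoxy-9a-(3-methylbut-2-en-1-yl)-2,3,9,9a-tetrahydro-1H-fluorene-1,4(4aH)-dione | CC(C)=CC[C@@]12C(=O)CCC(=O)[C@@H]1c1c(OC)ccc(OC)c1[C@H]2/C=C(C)\CBr | intermediate
20 | (4aR,9R,9aS)-5,8-dimethoxy-9a-(3-methylbut-2-en-1-yl)-4a,9-(2-methylprop-1-ene-1,3-diyl)-2,3,9,9a-tetrahydro-1H-fluorene-1,4(4aH)-dione | CC(C)=CC[C@@]12C(=O)CCC(=O)[C@@]13CC(C)=C[C@@H]2c1c(OC)ccc(OC)c13 | intermediate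
21 | lithium enolate of 20 (C1–O–Li, C1=C2 shown; the C4 regioisomer converges) | CC(C)=CC[C@@]12C(O[Li])=CCC(=O)[C@@]13CC(C)=C[C@@H]2c1c(OC)ccc(OC)c13 | intermediate
22 | (4aR,9R,9aS)-5,8-dimethoxy-9a-(3-methylbut-2-en-1-yl)-4a,9-(2-methylprop-1-ene-1,3-diyl)-9,9a-dihydro-1H-fluorene-1,4(4aH)-dione | CC(C)=CC[C@@]12C(=O)C=CC(=O)[C@@]13CC(C)=C[C@@H]2c1c(OC)ccc(OC)c13 | intermediate
23 | quinone of the target (arene ring as 5,8-dione; same three stereocentres) | CC(C)=CC[C@@]12C(=O)C=CC(=O)[C@@]13CC(C)=C[C@@H]2C4=C3C(=O)C=CC4=O | intermediate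
24 | CNP0166383.1 | CC(C)=CC[C@@]12C(=O)C=CC(=O)[C@@]13CC(C)=C[C@@H]2c1c(O)ccc(O)c13 | target

**Count and risks**

Total steps: 15. Longest linear sequence: 14 (steps 1–3, then 5–15).

Step 10 (key ring closure). Addition of the acyl-anion equivalent to the hindered, electron-rich indanone carbonyl may be slower than aldol consumption of the enolisable aldehyde, or the acyloin may revert. The fallback makes the C4–C4a bond reductively; it sets out from 15 and returns at 17. The acetal of 15 is hydrolysed with pyridinium p-toluenesulfonate in wet acetone with the silyl ether kept, which should give keto-aldehyde F1. SmI2 (THF, t-BuOH, −78 °C) should then effect ketyl–carbonyl pinacol cyclisation to the cis-fused 4,4a-diol F2. Parikh–Doering oxidation (SO3·pyridine, DMSO, Et3N) of the secondary carbinol should give the silylated α-ketol F3, and HF·pyridine removes the silyl group to give 17.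

Step 13 (bridging alkylation). The congested benzylic enolate may react so slowly that vinylogous loss of HBr to the arene-conjugated diene, or isomerisation of the (Z)-allylic bromide, overtakes C-alkylation. The fallback closes the same bond without external base; it sets out from 18 and returns at 20. Alcohol 18 is converted into methyl carbonate F4 (ClCO2Me, pyridine, CH2Cl2, 0 °C) and treated with Pd2(dba)3 and PPh3 in THF at 60 °C (Tsuji–Trost). Ionisation by zerovalent palladium gives the allyl complex and methoxide, which generates the benzylic enolate in situ. The six-membered closure onto the allyl terminus is geometrically less favourable than the SN2 closure, which is why it is the reserve.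

Step 7 (aldol at the quaternary centre). The tetrasubstituted enolate may act as a base toward the enolisable aldehyde, or the crowded aldolate may revert on warming. The fallback is a direct, irreversible C-acylation; it sets out from 11 and returns at 15, skipping step 8. Enolate 13 is treated at −78 °C with the imidazolide F5 of 4,4-dimethoxybutanoic acid (acid and 1,1'-carbonyldiimidazole), which should give diketone 15 with the same facial preference.

Further compounds
F1 | step 10 | 4-{(2R,3R)-3-[(Z)-3-(tert-butyldimethylsilyloxy)-2-methylprop-1-en-1-yl]-4,7-dimethoxy-2-(3-methylbut-2-en-1-yl)-1-oxo-2,3-dihydro-1H-inden-2-yl}-4-oxobutanal | COc1ccc(OC)c2C(=O)[C@@](CC=C(C)C)(C(=O)CCC=O)[C@H](/C=C(C)\CO[Si](C)(C)C(C)(C)C)c12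
F2 | step 10 | cis-fused 4,4a-diol: 4,4a-dihydroxy-9-[(Z)-3-(tert-butyldimethylsilyloxy)-2-methylprop-1-en-1-yl]-5,8-dimethoxy-9a-(3-methylbut-2-en-1-yl)-2,3,4,4a,9,9a-hexahydro-1H-fluoren-1-one (C4 epimers) | CC(C)=CC[C@@]12C(=O)CCC(O)[C@]1(O)c1c(OC)ccc(OC)c1[C@H]2/C=C(C)\CO[Si](C)(C)C(C)(C)C
F3 | step 10 | tert-butyldimethylsilyl ether of 17 at the allylic oxygen | CC(C)=CC[C@@]12C(=O)CCC(=O)[C@]1(O)c1c(OC)ccc(OC)c1[C@H]2/C=C(C)\CO[Si](C)(C)C(C)(C)C
F4 | step 13 | methyl carbonate of 18 at the allylic oxygen | CC(C)=CC[C@@]12C(=O)CCC(=O)[C@@H]1c1c(OC)ccc(OC)c1[C@H]2/C=C(C)\COC(=O)OC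
F5 | step 7 | 1-(4,4-dimethoxybutanoyl)-1H-imidazole | COC(OC)CCC(=O)n1ccnc1
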